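## Retrosynthetic overview

1. Target ⇐ its 4'-O-benzyl-5-O-methyl ether: one BCl3 operation removes the benzyl group and only the carbonyl-chelated 5-OMe.
2. Ring C is the only ring built and is formed last: O1–C2 by cyclodehydration of an o-hydroxyaryl α-methoxy-1,3-diketone, C2–C3 by C-aroylation of an ω-methoxy ketone enolate (Baker–Venkataraman type).
3. Ring A ketone ⇐ 2,3,4,5-tetramethoxyphenol + methoxyacetyl chloride (Fries); the phenol ⇐ 1,2,3,4-tetramethoxybenzene (ortho-lithiation, borylation, oxidation).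
4. Ring B acid chloride ⇐ methyl 4-hydroxy-2-methoxybenzoate (benzylation, saponification); rings A and B are bought as benzenes.

Assumption 1: the target has no stereocentre (it is achiral), so "single enantiomer" needs no stereocontrol and the SMILES carry no stereodescriptors.
Assumption 2: conjugate bases, salts and Lewis-acid (Li, B) adducts that only fall apart in the aqueous work-up are treated as work-up and are not numbered.

## Route

Step 1
Reactants: 1 1,2,3,4-tetramethoxybenzene
Product: 4 2,3,4,5-tetramethoxyphenol, via 2,3,4,5-tetramethoxyphenyllithium 2 (not isolated), via dimethyl 2,3,4,5-tetramethoxyphenylboronate 3 (not isolated)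
Conditions: n-BuLi, TMEDA, THF, 0 °C; B(OMe)3, −78 °C → rt; AcOH, 30% H2O2, 0 °C → rt; Na2S2O3 quench
Reagents that add atoms: n-butyllithium [Li]CCCC (Li of 2); trimethyl borate COB(OC)OC (B(OMe)2 of 3); hydrogen peroxide OO (phenol O of 4)
Why: Directed ortho-metalation (C5 and C6 are equivalent, so one aryllithium), borate trapping and oxidative ipso-hydroxylation of the boronate (B→O 1,2-aryl shift) give the phenol; no stereocentre is formed.

Step 2
Reactants: 4 2,3,4,5-tetramethoxyphenol; 5 methoxyacetyl chloride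
Product: 7 1-(2-hydroxy-3,4,5,6-tetramethoxyphenyl)-2-methoxyethan-1-one, via 2,3,4,5-tetramethoxyphenyl methoxyacetate 6 (not isolated)
Conditions: BF3·OEt2 (neat), 0 °C → 80 °C; then H2O/MeOH, 60 °C
Reagents that add atoms: none
Why: O-acylation followed by BF3-promoted Fries rearrangement can deliver the acyl group only to the single free ring position, ortho to the OH, and BF3 (unlike AlCl3) leaves the aryl methyl ethers intact.

Step 3
Reactants: 8 methyl 4-hydroxy-2-methoxybenzoate
Product: 10 4-(benzyloxy)-2-methoxybenzoic acid, via methyl 4-(benzyloxy)-2-methoxybenzoate 9 (not isolated)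
Conditions: BnBr, K2CO3, acetone, reflux; filter, concentrate; NaOH, MeOH/H2O, 60 °C; HCl to pH 2
Reagents that add atoms: benzyl bromide BrCc1ccccc1; sodium hydroxide [Na+].[OH-] (O of the CO2H)
Why: Williamson etherification of the only phenol followed by ester saponification; the benzyl ether is stable to aqueous base.

Step 4
Reactants: 7 1-(2-hydroxy-3,4,5,6-tetramethoxyphenyl)-2-methoxyethan-1-one; 10 4-(benzyloxy)-2-methoxybenzoic acid
Product: 13 2-[4-(benzyloxy)-2-methoxyphenyl]-3,5,6,7,8-pentamethoxy-4H-chromen-4-one, via 4-(benzyloxy)-2-methoxybenzoyl chloride 11 (not isolated), via alpha-methoxy-1,3-diketone 12 (not isolated)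
Conditions: 10, (COCl)2, cat. DMF, CH2Cl2, rt, evaporate; 7, LiHMDS (3.3 equiv), THF, −78 → −10 °C, then crude 11, −78 °C → rt; aq. HCl; crude 12, AcOH, 0.5% H2SO4, 90 °C
Reagents that add atoms: oxalyl chloride ClC(=O)C(Cl)=O (Cl of 11)
Why: The lithium phenoxide-enolate of 7 is C-aroylated by 11 (Claisen-type acylation, the direct variant of the Baker–Venkataraman diketone synthesis) and the o-hydroxyaryl 1,3-diketone closes ring C by acid-catalysed cyclodehydration, in which the transient CH(OMe) centre of 12 becomes sp2.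

Step 5
Reactants: 13 2-[4-(benzyloxy)-2-methoxyphenyl]-3,5,6,7,8-pentamethoxy-4H-chromen-4-one
Product: 14 5-hydroxy-2-(4-hydroxy-2-methoxyphenyl)-3,6,7,8-tetramethoxy-4H-chromen-4-one (5,4'-dihydroxy-3,6,7,8,2'-pentamethoxyflavone)
Conditions: BCl3 (5 equiv), C6HMe5 (3 equiv), CH2Cl2, −78 → 0 °C; then H2O
Reagents that add atoms: none
Why: Lewis-acid ether cleavage in which BCl3 removes the aryl benzyl ether (benzyl cation trapped by pentamethylbenzene) and, through the six-membered chelate with the C4 carbonyl, only the peri 5-OMe, leaving the 3-, 6-, 7-, 8- and 2'-OMe groups.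

## Compound list

1 | 1,2,3,4-tetramethoxybenzene | COc1ccc(OC)c(OC)c1OC | starting material
2 | (2,3,4,5-tetramethoxyphenyl)lithium | [Li]c1cc(OC)c(OC)c(OC)c1OC | intermediate
3 | dimethyl (2,3,4,5-tetramethoxyphenyl)boronate | COB(OC)c1cc(OC)c(OC)c(OC)c1OC | intermediate
4 | 2,3,4,5-tetramethoxyphenol | COc1cc(O)c(OC)c(OC)c1OC | intermediate
5 | methoxyacetyl chloride | COCC(Cl)=O | starting material
6 | 2,3,4,5-tetramethoxyphenyl 2-methoxyacetate | COCC(=O)Oc1cc(OC)c(OC)c(OC)c1OC | intermediate
7 | 1-(2-hydroxy-3,4,5,6-tetramethoxyphenyl)-2-methoxyethan-1-one | COCC(=O)c1c(O)c(OC)c(OC)c(OC)c1OC | intermediate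
8 | methyl 4-hydroxy-2-methoxybenzoate | COC(=O)c1ccc(O)cc1OC | starting material
9 | methyl 4-(benzyloxy)-2-methoxybenzoate | COC(=O)c1ccc(OCc2ccccc2)cc1OC | intermediate
10 | 4-(benzyloxy)-2-methoxybenzoic acid | OC(=O)c1ccc(OCc2ccccc2)cc1OC | intermediate
11 | 4-(benzyloxy)-2-methoxybenzoyl chloride | ClC(=O)c1ccc(OCc2ccccc2)cc1OC | intermediate
12 | 1-[4-(benzyloxy)-2-methoxyphenyl]-3-(2-hydroxy-3,4,5,6-tetramethoxyphenyl)-2-methoxypropane-1,3-dione (racemic, enolisable) | COc1cc(OCc2ccccc2)ccc1C(=O)C(OC)C(=O)c1c(O)c(OC)c(OC)c(OC)c1OC | intermediate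
13 | 2-[4-(benzyloxy)-2-methoxyphenyl]-3,5,6,7,8-pentamethoxy-4H-chromen-4-one | COc1cc(OCc2ccccc2)ccc1-c1oc2c(OC)c(OC)c(OC)c(OC)c2c(=O)c1OC | intermediate
14 | 5-hydroxy-2-(4-hydroxy-2-methoxyphenyl)-3,6,7,8-tetramethoxy-4H-chromen-4-one (achiral) | COc1cc(O)ccc1-c1oc2c(OC)c(OC)c(OC)c(O)c2c(=O)c1OC | target

## Step count and risks

Total step count: 5 (steps 1–5, five isolated products).
Longest linear sequence: 4 steps (1 → 4 → 7 → 13 → 14); the ring B branch (8 → 10) joins at step 4.

The three steps most likely to fail, in route order: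

**Step 2 (Fries acylation of a crowded, oxidation-prone penta-oxygenated ring).** The fallback sets out from 4 and comes back at 7. Compound 4 is O-methylated (MeI, K2CO3, acetone) to 1,2,3,4,5-pentamethoxybenzene F1. Intermolecular Friedel–Crafts acylation of F1 with 5 (AlCl3, Et2O/CH2Cl2, 0 °C → rt) gives 2-methoxy-1-(2,3,4,5,6-pentamethoxyphenyl)ethan-1-one F2. In the same pot AlCl3 removes one of the two equivalent ortho methyl groups of F2 through the ketone chelate, which gives 7.

**Step 4 (telescoped C-aroylation and cyclodehydration on a di-ortho-substituted ketone; O-acylation or incomplete conversion are the risks).** The fallback sets out from 7 and 10 and comes back at 12. Steglich esterification (EDC·HCl, DMAP, CH2Cl2) gives the isolated aryl ester 2,3,4,5-tetramethoxy-6-(methoxyacetyl)phenyl 4-(benzyloxy)-2-methoxybenzoate F3. A separate Baker–Venkataraman O→C acyl migration (KOH, pyridine, 50 °C) converts F3 into diketone 12, which is cyclised to 13 as in step 4.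

**Step 5 (one-pot double dealkylation; over-cleavage at 3-OMe or 6-OMe, or incomplete 5-demethylation, are the risks).** The fallback sets out from 13 and comes back at 14. The two cleavages are separated into orthogonal operations. Hydrogenolysis (H2, 10% Pd/C, EtOAc/MeOH, rt) gives 2-(4-hydroxy-2-methoxyphenyl)-3,5,6,7,8-pentamethoxy-4H-chromen-4-one F4. Chelation-controlled 5-O-demethylation of F4 with anhydrous AlCl3 in MeCN (rt → 50 °C, then dilute HCl) gives 14.

## Further compounds

F1 | step 2 | 1,2,3,4,5-pentamethoxybenzene | COc1cc(OC)c(OC)c(OC)c1OC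
F2 | step 2 | 2-methoxy-1-(2,3,4,5,6-pentamethoxyphenyl)ethan-1-one | COCC(=O)c1c(OC)c(OC)c(OC)c(OC)c1OC
F3 | step 4 | 2,3,4,5-tetramethoxy-6-(methoxyacetyl)phenyl 4-(benzyloxy)-2-methoxybenzoate | COCC(=O)c1c(OC(=O)c2ccc(OCc3ccccc3)cc2OC)c(OC)c(OC)c(OC)c1OC
F4 | step 5 | 2-(4-hydroxy-2-methoxyphenyl)-3,5,6,7,8-pentamethoxy-4H-chromen-4-one | COc1cc(O)ccc1-c1oc2c(OC)c(OC)c(OC)c(OC)c2c(=O)c1OC
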